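(All runs were generated by integration from invented constants, and the scatter is random.)

The target is the product wanted here, and it appears first: at 10.0 s in the autumn run it reads 10 % against 6 % of its isomer.

| flask | starting material | temperature | remark | time |
|---|---|---|---|---|
| autumn | 0.050 M | 20 °C | run made earlier |  |
| summer | 0.075 M | 32 °C | run made earlier |  |
| beta | 0.10 M | 25 °C |  | 2.0 min |
| alpha | 0.10 M | 40 °C |  | 2.0 min |

| run | time / s | starting material / % | isomer of the product / % | target / % |
|---|---|---|---|---|
| autumn | 10.0 | 86 | 6 | 10 |
| autumn | 20.0 | 77 | 13 | 13 |
| autumn | 40.0 | 60 | 31 | 11 |
| autumn | 90.0 | 39 | 53 | 7 |
| summer | 25.0 | 44 | 52 | 6 |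
| summer | 50.0 | 31 | 66 | 3 |
| summer | 80.0 | 20 | 76 | 3 |
| summer | 90.0 | 17 | 78 | 4 |

(each reading ± 1.5 percentage points)

- a species is counted by the starting material in it: one target or isomer of the product counts as two

* which of these there is most of at the end, counted by the starting material in it, beta (starting material / isomer of the product / target)
* which of these there is most of at the end, counted by the starting material in it, alpha (starting material / isomer of the product / target)
* the largest of these amounts at the end, in percent of the starting material charged, beta
* the largest of these amounts at the end, in percent of the starting material charged, alpha

The summer run looks contradictory. Between 50.0 s and 90.0 s starting material falls from 31 % to 17 % and isomer climbs from 66 % to 78 %, yet target, the apparent way through, reads 3 % and then 4 %. So compare rates at one moment. Between 20.0 s and 40.0 s of the autumn run, isomer gains 18 percentage points on a target pool near 12.0 %, so target is used at 0.0750 /s. Read from the autumn run, with its scatter, that is a half-life of 9.24 s, shorter than the 2.0 min asked, so a small pool can carry the flow, as a quasi-steady-state intermediate does.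

Now let the comparison drift: the making of target slows as starting material falls, yet the target readings stop falling. The last two summer readings, with their scatter, give 0.0455 for s, the late split, target divided by isomer once target has stopped falling.

Let a be the fraction of starting material left and c its charge. The reciprocal of a climbs about in a straight line with time t, so the reciprocal less one, over ct, gives k, the second-order constant of the fall of starting material; the last reading of each run gives 0.348 /M/s at 20 °C and 0.723 /M/s at 32 °C. Taken geometrically in temperature, my beta keeps 15.0 % and my alpha 6.60 %. Assuming that s, read at 32 °C, holds at both temperatures, the part gone, divided by one plus s, gives isomer, more than the starting material kept: 81.3 % in beta and 89.3 % in alpha.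

The forecast puts isomer of the product first in beta at 79 % and isomer of the product first in alpha at 88 %, each lower than my figure , and calls target's level “possibly a small equilibrium with the isomer”.

The flasks give isomer of the product at 80.9 % in beta and isomer of the product at 88.9 % in alpha.

    2 starting material → target (k = 0.230 /M/s, Ea = 39.0 kJ/mol)
    target ⇌ isomer of the product (K = 28.0, k = 0.130 /s, Ea = 74.0 kJ/mol, ΔH = 0 kJ/mol)
    (constants at 25 °C)

In beta at 2.00 min, target over isomer stands at 0.0469 against s of 0.0455, and the relaxation half-life of target and isomer, both directions together, is 0.0858 min, shorter than the 2.0 min. Target is then made at 0.920 of the rate at which it is used, each step taken net. Beta run at 0 °C instead holds 31.2 % target and 25.4 % isomer at the same time, a split larger than s at 1.23.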